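## The problem

1. The target is a monocyclic C30 triterpenoid acetate, numbered here as the open C30 chain. The ring is C2 (CMe2), C3 (CHOAc), C4, C5, C6 (bearing the methylidene carbon C26) and C7 (CH). The side chain runs from C8 to C24, with E double bonds at C10=C11, C14=C15 and C18=C19 and an isopropylidene end at C22=C23.
2. There are two stereocentres, C3 (S) and C7 (R), cis on the ring but separated by the quaternary C2. In a free monocycle either substituent can turn axial at small cost, so 1,3-induction that rests on conformational bias is weak in both directions.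
3. The bonds around C7 (C2–C7 and C7–C8) are the hindered ones, because C7 lies between the quaternary C2 and the sp2 carbon C6.
4. The C6=C26 methylidene is the least stable position for that double bond. Acid, metal hydrides or reversible hydrogen transfer would move it to C6=C7 or C5=C6, so it must be made regiospecifically and kept under neutral conditions afterwards.
5. The chain carries no heteroatom, so the join must leave no trace. It must preserve three E-trisubstituted alkenes, one of which (C10=C11) has its methyl on the ring side because of the tail-to-tail junction at C12–C13. No commercial polyprenyl unit contains that pattern.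
6. The four chain alkenes are as nucleophilic as any alkene that could close the ring. A cationic, radical or electrophilic ring closure run in their presence has to be stopped after one ring. The chain also excludes peracids, halonium reagents, strong acid and unselective hydroboration, and the acetate excludes organolithiums and hydrides late in the route.
7. Three features make the key step possible. The oxygen on C3 and carbon C8 on C7 stand cis-1,3 on the ring C2–C7. C9 is a plain CH2, so O3 and C9 are in a 1,5-relationship that one SiMe2 unit can bridge. The methylidene C6=C26 sits next to C7, which is the pattern left when a C7 radical adds to the inner carbon of a terminal alkyne.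

## Retrosynthesis

**C9–C10 (sp3–sp2).**
- 21 is cut into the iodide 12 and the alkenyl iodide 19. 12 holds eleven skeletal carbons, both stereocentres and the acetate, and is used as its zinc reagent 20. 19 holds nineteen carbons, no stereocentre and all the alkene geometry.
- The neighbouring cuts are worse. C7–C8 is neopentylic and would have to set C7 in the joining step. C8–C9 needs an allylic electrophile with an SN2/SN2' ambiguity. C12–C13 is an allyl–allyl coupling and puts an E alkene on the ring half.
- The forward reaction must keep the C10=C11 geometry and tolerate the acetate and the methylidene. A neutral alkyl–alkenyl Negishi coupling does this.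

**C10–I, C10–CH3 and C12–C13.**
- 19 comes from syn-hydrometalation and iodinolysis (through 18) of the trienyne 17.
- 17 comes from 13 and 14 through the dianion 15 and the acetylide 16, followed by C-methylation.
- Carbonyl olefination at C10 would give E/Z mixtures, and methyl-metalation of a terminal alkyne would put the methyl on C11. An internal methyl alkyne places it on C10.
- The precursor 13 already holds two E alkenes. The forward steps must not isomerise them and must put the metal on C10.

**C9–I and C3–OAc back to one silicon atom.**
- 12 comes from 11 and 11 from the diol 10.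
- Both hydroxyl groups of 10 are traced to the bicyclic siloxane 9, in which C9–Si is the masked primary alcohol and O3–Si the masked carbinol.
- This turns the cis-1,5-diol pattern into a ring.

**C8–C9 and C6–C7 (key step).**
- 9 is opened at two C–C bonds to the acyclic bromomethylsilyl ether 7. 7 has one stereocentre and no ring.
- Cutting C2–C7 instead would bring back a polyene-type closure at the quaternary carbon. Cutting C6–C7 alone would leave C7 to a weak chair preference.
- Cutting both bonds lets the tether close first (to radical 8), so that the ring closure can only give the cis isomer.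
- The forward cascade needs endo attack on the vinyl group, exo attack on the alkyne, and hydrogen transfer only at the end.

**C2–C3.**
- 7 is the silyl ether of 6.
- 6 is cut next to the quaternary carbon into 2 (from 1) and 3. The allene 3 serves as its prenylborane 4 and delivers C2 through its γ-carbon (borinate 5).
- One step forms the quaternary carbon, the carbinol and the vinyl group, and the borane sets C3. Every later stereochemical event is derived from C3.

## Roads not taken

**Alternative 1:**
- The cut is C2–C7 in the complete C30 chain.
- The forward key step is opening of (3S)-2,3-oxidosqualene A1 at C2, by Cp2TiCl (trivalent titanium) or a Lewis acid. This is followed by 6-endo closure onto C6=C7 and termination at C26 to give the alcohol A2, which is acetylated to 21.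
- It is the shortest route on paper.
- One of six trisubstituted alkenes of the parent hexaene must first be singled out enantioselectively.
- After the first ring the reactive centre at C6 lies within reach of C10=C11, so further cyclisation and premature quenching compete with termination.
- Nothing in the substrate forces loss of hydrogen from C26 rather than from C5 or C7.
- All by-products are isomers of nearly equal polarity.
- In the chosen plan the ring is closed before any polyene is present, and the alkyne carbon count fixes the methylidene.

**Alternative 2:**
- The cut is C7–C8 at a flattened C7.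
- A β-chloro enal A3, reached from a desymmetrised cyclic 1,3-diketone, would be cross-coupled with a C21 alkyl-metal to give the tetrasubstituted enal A4.
- Reduction of the tosylhydrazone of A4 would give an allylic diazene. Its retro-ene loss of N2 delivers hydrogen to C7 and moves the double bond to C6=C26.
- The coupling and the transposition are both sound, but the face of hydrogen delivery depends only on which half-chair the C3 acetate prefers. With C7 sp2 one 1,3-diaxial contact is missing, so that preference is small.
- The C21 chain with a handle at C8 also needs more steps than 19.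
- The chosen plan replaces a conformational bias with a geometric constraint.

**Alternative 3:**
- The cuts are C2–C7 and C3–C8 by strain.
- A vinylketene from an acyclic C10 dienoyl chloride would undergo intramolecular [2+2] cycloaddition to the cyclobutanone A5. A5 already holds the ring, the gem-dimethyl carbon, the methylidene and a cis one-carbon bridge.
- Baeyer–Villiger oxidation with retention would then give the lactone A6.
- The migrating carbon has to be C3, whereas its competitor C7 is allylic and should migrate at least as well.
- A5 is racemic, and peracids also threaten the methylidene.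
- In A6 the chain would have to be attached at the carbonyl carbon C8, which must then be reduced to CH2 next to a β,γ-double bond.
- The chosen plan keeps the idea of a cis bridge but builds it from the C3 oxygen, with C9 as a ready handle.

Key step: step 4

Remark on the chemistry: (2E,6E)-farnesyl bromide 13 is taken as the isomerically pure commercial grade. Its two E double bonds are carried unchanged into C14=C15 and C18=C19.

## Steps

Step 1
Reactants: 1 pent-4-yn-1-ol
Product: 2 pent-4-ynal
Conditions: PhI(OAc)2 (1.1 equiv), TEMPO (10 mol %), CH2Cl2, rt
Reagents that add atoms: none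
Why: The oxoammonium (TEMPO) oxidation stops at the aldehyde and leaves the terminal alkyne untouched; the volatile 2 is carried on as a dried solution.

Step 2
Reactants: 2 pent-4-ynal; 3 3-methylbuta-1,2-diene
Product: 6 (4S)-3,3-dimethyloct-1-en-7-yn-4-ol, via prenylborane 4 (not isolated), via borinate 5 (not isolated)
Conditions: (+)-Ipc2BH (from (−)-α-pinene), 3, THF, −25 °C; 2, Et2O, −78 °C; NaOH, H2O2, 0 °C → rt
Reagents that add atoms: none
Why: Hydroboration of 3 at its CH2 terminus gives 4, which adds to 2 through its γ-carbon in a closed chair (Brown-type allylboration), so the C2–C3 bond, the quaternary C2 and the vinyl group C7=C8 form together. The isopinocampheyl groups from (−)-α-pinene select the aldehyde face that gives the 4S carbinol (C3 S of 21), in the sense known for unbranched aliphatic aldehydes. Oxidative work-up cleaves 5.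

Step 3
Reactants: 6 (4S)-3,3-dimethyloct-1-en-7-yn-4-ol
Product: 7 (bromomethyl)dimethyl{[(4S)-3,3-dimethyloct-1-en-7-yn-4-yl]oxy}silane
Conditions: BrCH2SiMe2Cl, Et3N, DMAP (cat.), CH2Cl2, 0 °C → rt
Reagents that add atoms: (bromomethyl)chlorodimethylsilane, C[Si](C)(Cl)CBr
Why: This is an ordinary O-silylation, and the small chlorosilane reaches the neopentylic carbinol. The tether brings in C9 and the radical precursor, and 7 is used without chromatography on acidic silica.

Step 4
Reactants: 7 (bromomethyl)dimethyl{[(4S)-3,3-dimethyloct-1-en-7-yn-4-yl]oxy}silane
Product: 9 (1S,6R)-3,3,10,10-tetramethyl-7-methylidene-2-oxa-3-silabicyclo[4.3.1]decane, via oxasilepanyl radical 8 (not isolated)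
Conditions: Bu3SnH (1.3 equiv) and AIBN (0.2 equiv) by syringe pump over 12 h into 7 (2 mM), benzene, 80 °C
Reagents that add atoms: none
Why: Proposed new method: the stannyl radical abstracts bromine from 7, and the nucleophilic α-silyl radical at C9 adds to the unsubstituted alkene terminus C8 in the 7-endo mode, closing the oxasilepane ring O–Si–C9–C8–C7–C2–C3; the long Si–C and Si–O bonds favour endo attack in homoallylic ethers of this kind, and the 6-exo position C7 is neopentylic next to C2. The secondary radical 8 at C7 then attacks the inner alkyne carbon C6 in the 6-exo-dig mode, closing the carbocycle C2–C3–C4–C5–C6–C7, and the vinyl radical at C26 takes hydrogen from Bu3SnH, so the methylidene is fixed by the carbon count of the alkyne and cannot end up endocyclic. The closest known reactions are the radical cyclisation of (bromomethyl)dimethylsilyl ethers of homoallylic alcohols and silicon-tethered radical cascades that end on alkynes; the new element is their combination into a bridged bicyclo[4.3.1] system. The only new stereocentre, C7, is controlled by the tether: O on C3 and C8 on C7 are already joined through Si and C9 when C6–C7 forms, and a four-atom bridge can span positions 1 and 3 of the new six-membered ring on one face only, so only the cis (3S,7R) arrangement can close, whatever face a free radical would prefer. Three selectivities are needed: bromine abstraction before stannyl addition to the alkyne (secured by the reactive primary α-silyl bromide), alkene before alkyne for the first radical (secured by the terminal CH2 and the gem-dimethyl effect of C2), and cyclisation of 8 before hydrogen transfer (secured by high dilution and slow addition).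

Step 5
Reactants: 9 (1S,6R)-3,3,10,10-tetramethyl-7-methylidene-2-oxa-3-silabicyclo[4.3.1]decane
Product: 10 (1S,3R)-3-(2-hydroxyethyl)-2,2-dimethyl-4-methylidenecyclohexan-1-ol
Conditions: H2O2 (30 % aq.), KF, KHCO3, THF–MeOH (1:1), rt → 40 °C
Reagents that add atoms: hydrogen peroxide, OO
Why: In the Tamao oxidation, peroxide adds to the alkoxy-activated silicon, C9 shifts from Si to O, and both Si–O links are hydrolysed. No stereocentre is touched, and basic H2O2 does not epoxidise an unactivated methylidene. The freed ring relaxes to the diequatorial chair.

Step 6
Reactants: 10 (1S,3R)-3-(2-hydroxyethyl)-2,2-dimethyl-4-methylidenecyclohexan-1-ol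
Product: 11 (1S,3R)-3-(2-iodoethyl)-2,2-dimethyl-4-methylidenecyclohexan-1-ol
Conditions: I2, PPh3, imidazole, CH2Cl2, 0 °C
Reagents that add atoms: iodine, II
Why: In this Appel-type iodination the primary C9 hydroxyl forms the alkoxyphosphonium salt and is displaced by iodide. The C3 hydroxyl is secondary and neopentylic and should not react at 0 °C.

Step 7
Reactants: 11 (1S,3R)-3-(2-iodoethyl)-2,2-dimethyl-4-methylidenecyclohexan-1-ol
Product: 12 (1S,3R)-3-(2-iodoethyl)-2,2-dimethyl-4-methylidenecyclohexyl acetate
Conditions: Ac2O, Et3N, DMAP (cat.), CH2Cl2, 0 °C → rt
Reagents that add atoms: acetic anhydride, CC(=O)OC(C)=O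
Why: DMAP-catalysed acylation of the hindered carbinol occurs with retention at C3. It installs the acetate of the target before the polyene is attached and removes the free hydroxyl that could displace the iodide.

Step 8
Reactants: 13 (2E,6E)-farnesyl bromide; 14 propyne
Product: 17 (6E,10E)-7,11,15-trimethylhexadeca-6,10,14-trien-2-yne, via 1,3-dilithiopropyne 15 (not isolated), via lithium acetylide 16 (not isolated)
Conditions: 14, n-BuLi (2 equiv), TMEDA, Et2O–hexane, −78 → 0 °C; 13, −78 °C → rt; MeI, THF–DMPU, 0 °C → rt
Reagents that add atoms: iodomethane, CI
Why: Double deprotonation of 14 gives 15, whose propargylic carbanion is the more reactive site. SN2 attack at the allylic CH2Br of 13 forms C12–C13 without touching the E alkenes. The remaining acetylide 16 is C-methylated in the same flask, and this methyl becomes the methyl on C10.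

Step 9
Reactants: 17 (6E,10E)-7,11,15-trimethylhexadeca-6,10,14-trien-2-yne
Product: 19 (2E,6E,10E)-2-iodo-7,11,15-trimethylhexadeca-2,6,10,14-tetraene, via alkenylzirconocene 18 (not isolated)
Conditions: Cp2Zr(H)Cl (1.5 equiv), THF, rt → 45 °C; I2, THF, −78 → 0 °C
Reagents that add atoms: iodine, II
Why: Hydrozirconation is a syn addition, and with excess Cp2Zr(H)Cl the regioisomers equilibrate towards zirconium on the less hindered, methyl-bearing carbon C10. Iodinolysis proceeds with retention and gives the E iodide, with iodine trans to C12. The trisubstituted alkenes are inert to the reagent, and the C–Zr bond consumes iodine faster than they could.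

Step 10
Reactants: 12 (1S,3R)-3-(2-iodoethyl)-2,2-dimethyl-4-methylidenecyclohexyl acetate; 19 (2E,6E,10E)-2-iodo-7,11,15-trimethylhexadeca-2,6,10,14-tetraene
Product: 21 (1S,3R)-2,2-dimethyl-4-methylidene-3-[(3E,7E,11E)-3,8,12,16-tetramethylheptadeca-3,7,11,15-tetraen-1-yl]cyclohexyl acetate, via alkylzinc iodide 20 (not isolated)
Conditions: Zn dust (activated with BrCH2CH2Br and Me3SiCl), LiCl, THF, 25 → 40 °C; 19, Pd(dppf)Cl2 (5 mol %), THF, 25 → 45 °C
Reagents that add atoms: none
Why: Zinc insertion into the primary iodide tolerates the acetate, and a species centred on C9 has only a 4-exo or 5-endo path to the methylidene, so it should not cyclise. The alkyl–alkenyl Negishi coupling forms C9–C10 with retention of the C10=C11 geometry, and the chelating dppf favours reductive elimination over β-hydride elimination. The medium is neutral, so the methylidene and both stereocentres are left as set.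

## Compound list

1 | pent-4-yn-1-ol | C#CCCCO | starting material
2 | pent-4-ynal | C#CCCC=O | intermediate
3 | 3-methylbuta-1,2-diene | CC(C)=C=C | starting material
4 | B-(3-methylbut-2-en-1-yl)diisopinocampheylborane (Ipc groups from (−)-α-pinene) | CC(C)=CCB([C@H]1C[C@H]2C[C@@H]([C@@H]1C)C2(C)C)[C@H]1C[C@H]2C[C@@H]([C@@H]1C)C2(C)C | intermediate
5 | diisopinocampheylborinate of 6 | C#CCC[C@H](OB([C@H]1C[C@H]2C[C@@H]([C@@H]1C)C2(C)C)[C@H]1C[C@H]2C[C@@H]([C@@H]1C)C2(C)C)C(C)(C)C=C | intermediate
6 | (4S)-3,3-dimethyloct-1-en-7-yn-4-ol | C#CCC[C@H](O)C(C)(C)C=C | intermediate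
7 | (bromomethyl)dimethyl{[(4S)-3,3-dimethyloct-1-en-7-yn-4-yl]oxy}silane | C#CCC[C@H](O[Si](C)(C)CBr)C(C)(C)C=C | intermediate
8 | (7S)-7-(but-3-yn-1-yl)-2,2,6,6-tetramethyl-1,2-oxasilepan-5-yl radical | C#CCC[C@@H]1O[Si](C)(C)CC[CH]C1(C)C | intermediate
9 | (1S,6R)-3,3,10,10-tetramethyl-7-methylidene-2-oxa-3-silabicyclo[4.3.1]decane | C=C1CC[C@@H]2O[Si](C)(C)CC[C@H]1C2(C)C | intermediate
10 | (1S,3R)-3-(2-hydroxyethyl)-2,2-dimethyl-4-methylidenecyclohexan-1-ol | C=C1CC[C@H](O)C(C)(C)[C@@H]1CCO | intermediate
11 | (1S,3R)-3-(2-iodoethyl)-2,2-dimethyl-4-methylidenecyclohexan-1-ol | C=C1CC[C@H](O)C(C)(C)[C@@H]1CCI | intermediate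
12 | (1S,3R)-3-(2-iodoethyl)-2,2-dimethyl-4-methylidenecyclohexyl acetate | C=C1CC[C@H](OC(C)=O)C(C)(C)[C@@H]1CCI | intermediate
13 | (2E,6E)-farnesyl bromide | CC(C)=CCC/C(C)=C/CC/C(C)=C/CBr | starting material
14 | propyne | CC#C | starting material
15 | 1,3-dilithiopropyne | [Li]CC#C[Li] | intermediate
16 | lithium (5E,9E)-6,10,14-trimethylpentadeca-5,9,13-trien-1-yn-1-ide | [Li]C#CCC/C=C(\C)CC/C=C(\C)CCC=C(C)C | intermediate
17 | (6E,10E)-7,11,15-trimethylhexadeca-6,10,14-trien-2-yne | CC#CCC/C=C(\C)CC/C=C(\C)CCC=C(C)C | intermediate
18 | chlorobis(cyclopentadienyl)[(2E,6E,10E)-7,11,15-trimethylhexadeca-2,6,10,14-tetraen-2-yl]zirconium | C/C(=C\CC/C=C(\C)CC/C=C(\C)CCC=C(C)C)[Zr](Cl)(C1C=CC=C1)C1C=CC=C1 | intermediate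
19 | (2E,6E,10E)-2-iodo-7,11,15-trimethylhexadeca-2,6,10,14-tetraene | C/C(I)=C\CC/C=C(\C)CC/C=C(\C)CCC=C(C)C | intermediate
20 | {2-[(1R,3S)-3-acetoxy-2,2-dimethyl-6-methylidenecyclohexyl]ethyl}zinc iodide | C=C1CC[C@H](OC(C)=O)C(C)(C)[C@@H]1CC[Zn]I | intermediate
21 | (1S,3R)-2,2-dimethyl-4-methylidene-3-[(3E,7E,11E)-3,8,12,16-tetramethylheptadeca-3,7,11,15-tetraen-1-yl]cyclohexyl acetate | C=C1CC[C@H](OC(C)=O)C(C)(C)[C@@H]1CC/C(C)=C/CC/C=C(\C)CC/C=C(\C)CCC=C(C)C | target

## Count and risks

Total steps: 10. Longest linear sequence: 8 (steps 1 to 7, then step 10).

**Step 4 (key step, proposed new method).**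
- What may go wrong:
  - The most likely failure is hydrogen transfer from Bu3SnH to the secondary radical, or a 1,5-hydrogen shift from the propargylic C5, before the 6-exo-dig closure. The bridged closure requires the butynyl arm to stand axial on the seven-membered ring, and addition to an alkyne is slower than to an alkene.
  - A second failure is initial attack of the α-silyl radical on the alkyne arm.
- Fallback with known chemistry, from 6 back to 21:
  - 6 is acetylated to the enyne acetate F1.
  - Pd(OAc)2-catalysed borylative cyclisation of F1 with B2pin2 and MeOH gives the ring boronate F2. The sequence is hydropalladation of the alkyne, 6-exo carbopalladation of the vinyl group and boryl transfer. C7 is set by a chair with an equatorial acetate, and the diastereomers are separated at this stage.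
  - Matteson homologation of F2 with LiCH2Cl gives the homologous boronate F3.
  - Suzuki–Miyaura coupling of F3 with 19 (Pd(dppf)Cl2, K3PO4, aqueous THF) returns to the route at 21.

**Step 9.**
- What may go wrong: the zirconium regioisomers may equilibrate incompletely, because methyl and CH2R differ little in size. Some iodine would then sit on C11, and the isomer would be hard to remove.
- Fallback, from 13 back to 21:
  - 13 is alkylated with the lithium enolate of tert-butyl acetate to give the trienoate F4.
  - Reduction with i-Bu2AlH at −78 °C gives the trienal F5.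
  - Olefination with CBr4 and PPh3 gives the 1,1-dibromoalkene F6.
  - Negishi monoalkylation of F6 with 20, selective for the bromine trans to C12, gives the Z bromoalkene F7.
  - Methylation of F7 with Me2Zn and Pd(P(t-Bu)3)2, with retention, returns to the route at 21.

**Step 6.**
- What may go wrong: the C3 hydroxyl may displace the activated C9 oxygen (or, later, the iodide) and close a bridged six-membered ether, since the two groups are cis.
- Fallback, from 10 back to 12:
  - Both hydroxyls of 10 are acetylated to give the diacetate F8.
  - Brief methanolysis (K2CO3, MeOH, 0 °C) removes only the unhindered primary acetate and gives the hydroxy acetate F9.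
  - Iodination of F9 (I2, PPh3, imidazole) returns to the route at 12. No leaving group is ever present beside a free C3 hydroxyl.

**Step 2.**
- What may go wrong: facial selectivity may be incomplete with a small, unbranched aldehyde, and volatile 2 may be lost.
- Fallback, from 2 back to 6:
  - Zinc-mediated Barbier addition of prenyl bromide to 2, with γ-attack, gives the racemic alcohol F10.
  - Dess–Martin oxidation gives the ketone F11.
  - Corey–Bakshi–Shibata reduction of F11 with the (R)-methyl oxazaborolidine and catecholborane at −78 °C returns to the route at 6. The large difference between the tert-alkyl and primary alkyl flanks is what this reduction exploits.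

**Step 10.**
- What may go wrong: zinc insertion may be sluggish, 20 may be protonated, or β-hydride elimination on palladium may occur during coupling with the α-branched alkenyl iodide.
- Fallback, from 12 and 18 back to 21: the polarity is reversed, and the alkenylzirconocene 18 is coupled directly with the alkyl iodide 12 (Pd(acac)2, LiBr, THF–NMP). No alkylzinc reagent is needed and no new isolated compound is made.

## Further compounds

F1 | step 4 | (4S)-3,3-dimethyloct-1-en-7-yn-4-yl acetate | C#CCC[C@H](OC(C)=O)C(C)(C)C=C
F2 | step 4 | (1S,3R)-2,2-dimethyl-4-methylidene-3-[(4,4,5,5-tetramethyl-1,3,2-dioxaborolan-2-yl)methyl]cyclohexyl acetate | C=C1CC[C@H](OC(C)=O)C(C)(C)[C@@H]1CB1OC(C)(C)C(C)(C)O1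
F3 | step 4 | (1S,3R)-2,2-dimethyl-4-methylidene-3-[2-(4,4,5,5-tetramethyl-1,3,2-dioxaborolan-2-yl)ethyl]cyclohexyl acetate | C=C1CC[C@H](OC(C)=O)C(C)(C)[C@@H]1CCB1OC(C)(C)C(C)(C)O1
F4 | step 9 | tert-butyl (4E,8E)-5,9,13-trimethyltetradeca-4,8,12-trienoate | CC(C)(C)OC(=O)CC/C=C(\C)CC/C=C(\C)CCC=C(C)C
F5 | step 9 | (4E,8E)-5,9,13-trimethyltetradeca-4,8,12-trienal | O=CCC/C=C(\C)CC/C=C(\C)CCC=C(C)C
F6 | step 9 | (5E,9E)-1,1-dibromo-6,10,14-trimethylpentadeca-1,5,9,13-tetraene | BrC(Br)=CCC/C=C(\C)CC/C=C(\C)CCC=C(C)C
F7 | step 9 | (1S,3R)-3-[(3Z,7E,11E)-3-bromo-8,12,16-trimethylheptadeca-3,7,11,15-tetraen-1-yl]-2,2-dimethyl-4-methylidenecyclohexyl acetate | C=C1CC[C@H](OC(C)=O)C(C)(C)[C@@H]1CC/C(Br)=C/CC/C=C(\C)CC/C=C(\C)CCC=C(C)C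
F8 | step 6 | (1S,3R)-3-(2-acetoxyethyl)-2,2-dimethyl-4-methylidenecyclohexyl acetate | C=C1CC[C@H](OC(C)=O)C(C)(C)[C@@H]1CCOC(C)=O
F9 | step 6 | (1S,3R)-3-(2-hydroxyethyl)-2,2-dimethyl-4-methylidenecyclohexyl acetate | C=C1CC[C@H](OC(C)=O)C(C)(C)[C@@H]1CCO
F10 | step 2 | rac-3,3-dimethyloct-1-en-7-yn-4-ol | C#CCCC(O)C(C)(C)C=C
F11 | step 2 | 3,3-dimethyloct-1-en-7-yn-4-one | C#CCCC(=O)C(C)(C)C=C
F0 | step 10 | none | none
A1 | alternative 1 | (3S)-2,3-oxidosqualene | CC(C)=CCC/C(C)=C/CC/C(C)=C/CC/C=C(\C)CC/C=C(\C)CC[C@@H]1OC1(C)C
A2 | alternative 1 | (1S,3R)-2,2-dimethyl-4-methylidene-3-[(3E,7E,11E)-3,8,12,16-tetramethylheptadeca-3,7,11,15-tetraen-1-yl]cyclohexan-1-ol | C=C1CC[C@H](O)C(C)(C)[C@@H]1CC/C(C)=C/CC/C=C(\C)CC/C=C(\C)CCC=C(C)C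
A3 | alternative 2 | (1S)-3-chloro-4-formyl-2,2-dimethylcyclohex-3-en-1-yl acetate | O=CC1=C(Cl)C(C)(C)[C@@H](OC(C)=O)CC1
A4 | alternative 2 | (1S)-4-formyl-2,2-dimethyl-3-[(3E,7E,11E)-3,8,12,16-tetramethylheptadeca-3,7,11,15-tetraen-1-yl]cyclohex-3-en-1-yl acetate | O=CC1=C(CC/C(C)=C/CC/C=C(\C)CC/C=C(\C)CCC=C(C)C)C(C)(C)[C@@H](OC(C)=O)CC1
A5 | alternative 3 | 7,7-dimethyl-2-methylidenebicyclo[3.1.1]heptan-6-one (formed as the racemate, drawn as the enantiomer that maps onto 21) | C=C1CC[C@@H]2C(=O)[C@H]1C2(C)C
A6 | alternative 3 | 8,8-dimethyl-2-methylidene-6-oxabicyclo[3.2.1]octan-7-one (same enantiomeric series) | C=C1CC[C@@H]2OC(=O)[C@H]1C2(C)C
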